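We read the target as a late stop on the road: the cedar run ends with 0.8% of it against a scatter of 0.5 percentage points, beside 8.1% of intermediate. So the first thing to ask of a molecule of substrate is whether it has left the substrate at all.

| flask | substrate | partner | temperature | remark | time |
|---|---|---|---|---|---|
| alder | 20 mM | 3.5 equiv | −40 °C | run made earlier |  |
| cedar | 20 mM | 5.5 equiv | −15 °C | run made earlier |  |
| ash | 40 mM | 2.5 equiv | −40 °C | run made earlier |  |
| gamma | 20 mM | 2.50 equiv | −35 °C |  | 2.0 d |
| theta | 20 mM | 2.50 equiv | 5 °C |  | 2.0 d |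
| zeta | 20 mM | 2.50 equiv | −15 °C |  | 2.0 d |

alder run (percent of the substrate charged)

| time / d | intermediate / % | target / % |
|---|---|---|
| 0.208 | 0 | 0 |
| 0.333 | 0 | 0 |
| 0.417 | 0 | 0.6 |
| 0.625 | 0 | 0 |
| 1.04 | 0.5 | 0.4 |
| 1.67 | 0.6 | 0.3 |
| 2.50 | 0.3 | 0.4 |

cedar run (percent of the substrate charged)

| time / h | intermediate / % | target / % |
|---|---|---|
| 1.00 | 0.4 | 0.4 |
| 3.00 | 1.8 | 0 |
| 6.00 | 2.6 | 0 |
| 10.0 | 4.5 | 0 |
| 15.0 | 7.1 | 0.9 |
| 20.0 | 8.1 | 0.8 |

ash run (percent of the substrate charged)

| time / d | intermediate / % | target / % |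
|---|---|---|
| 0.208 | 0 | 0 |
| 0.333 | 0 | 0 |
| 0.625 | 0.1 | 0.2 |
| 1.25 | 0.6 | 0 |
| 2.50 | 0.6 | 0.2 |

(each reading ± 0.5 percentage points)

1. the best flask by amount of intermediate, in percent of the substrate charged; "all alike" if 1.5 percentage points covers them all (gamma / theta / zeta / all alike)
2. amount of intermediate at the end, in percent of the substrate charged, gamma
3. amount of intermediate at the end, in percent of the substrate charged, theta
4. amount of intermediate at the end, in percent of the substrate charged, zeta

Intermediate plus target at the end of the cedar run give a first-order constant of 0.112 d⁻¹ at −15 °C; this is the leaving constant, the chance per day that a molecule of substrate departs. The alder and ash runs together read 0.00300 d⁻¹ at −40 °C. Alder has 3.5 equiv of partner on 20 mM and ash 2.5 equiv on 40 mM, yet they end at 0.700% and 0.800%. Those two sums lie within the scatter and prove nothing, but we take the leaving constant as free of partner. Carrying the same step per kelvin gives 0.00619 d⁻¹ for gamma and 2.02 d⁻¹ for theta.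

At the next fork we take intermediate to leave for target. Taken as pseudo-first-order in partner, the cedar readings give a poor 0.108 d⁻¹ at 2.50 equiv and −15 °C, close to the leaving constant.

Two extreme flasks can be solved in the head. If intermediate has no exit, it holds one minus exp(−kt); if its exit matches the leaving constant, it holds kt·exp(−kt). For zeta these give 20.0% and 17.9%, so we commit to that narrow range. For gamma we commit to 1.23%. For theta they stand wide apart, 98.2% and 7.08%, and we cannot read how the exit climbs with temperature; so we take the middle, 52.6%, and, as that stands higher than the zeta range, theta as best.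

The forecast differs from us on the leaving step, “Assuming first order in partner”: 0.8% for gamma, 12% for theta, 7.5% for zeta, best theta.

The flasks give 0.677% for gamma, 54.8% for theta and 19.4% for zeta, with theta best.

    substrate → intermediate (k = 2.73 × 10⁻⁵ s⁻¹, Ea = 90.0 kJ mol⁻¹)
    partner + intermediate → target (k = 9.42 × 10⁻⁵ M⁻¹ s⁻¹, Ea = 56.0 kJ mol⁻¹)
    2 intermediate → homo product (k = 1.03 × 10⁻⁵ M⁻¹ s⁻¹, Ea = 63.0 kJ mol⁻¹)
    partner + target → over-reaction product (k = 1.42 × 10⁻⁴ M⁻¹ s⁻¹, Ea = 76.0 kJ mol⁻¹)
    (constants at 5 °C)

In zeta at 2.00 d, intermediate is made 7.55 times faster than it is used up, each step taken net, and 20.7% of the substrate has gone. Put on the zeta flask read at 8.0 d, the leaving constant of 0.112 d⁻¹ leaves 40.8% of the substrate, and that flask holds 39.6%.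

The data are calculated on assumed constants; scatter was added.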